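**Plan**
- Retrosynthesis: first cut the enone C(=O)–Cα bond (formyl C–H of a chroman-6-carbaldehyde plus the terminal carbon of an arylacetylene). Then take the C3 carbinol back through a 3,4-epoxide to the C3=C4 chromene. Then open the pyran (O1–C2 and C4–C4a) back to an aryl 1,1-dimethylpropargyl ether of methyl 2,4,6-trihydroxybenzoate.
- Forward: para-O-propargylation, MOM capping of the two ortho oxygens, and propargyl Claisen/oxa-6π closure of the pyran (ring B) onto the benzene ring (ring A). Then asymmetric epoxidation, hydride opening with ester reduction, reoxidation to the aldehyde, release of one ortho phenol, joining of the chain, and global MOM removal.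
- Stereochemistry: C3 (R) is set by catalyst-controlled epoxidation of C3=C4 and kept because hydride enters at C4. The E-alkene comes from syn addition of Rh–H across the alkyne.
- Enabling feature: the phenolic OH on C5 of ring A, ortho to the formyl carbon on C6, binds rhodium as a phenoxide and holds the acyl rhodium hydride in a five-membered chelate (O–C5–C6–C(=O)–Rh). The aldehyde C–H therefore adds across the alkyne instead of losing CO.

Key step: step 9

Remark: C3 is taken as (R), as the SMILES encodes; the (R,R)-salen complex is assigned to the (3R,4R)-epoxide by analogy with other 2,2-dimethylchromenes (the antipodal complex would be used if correlation showed the opposite sense); 1, 2 and 12 are taken as purchasable.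

**Step 1**
Reactants: 1 methyl 2,4,6-trihydroxybenzoate; 2 3-chloro-3-methylbut-1-yne
Product: 3 methyl 2,6-dihydroxy-4-[(2-methylbut-3-yn-2-yl)oxy]benzoate
Conditions: K2CO3, KI, CuI (5 mol %), acetone, 56 °C
Reagents that add atoms: none
Why: Copper-assisted O-propargylation (Williamson-type etherification with a tertiary propargylic chloride) should take place at the para OH, the most acidic phenol and the only one not hydrogen-bonded to the ester.

**Step 2**
Reactants: 3 methyl 2,6-dihydroxy-4-[(2-methylbut-3-yn-2-yl)oxy]benzoate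
Product: 4 methyl 2,6-bis(methoxymethoxy)-4-[(2-methylbut-3-yn-2-yl)oxy]benzoate
Conditions: NaH, MOMCl, DMF, 0 °C to rt
Reagents that add atoms: chloromethyl methyl ether (MOMCl), COCCl
Why: MOM etherification of the two sodium phenoxides caps both oxygens ortho to the ester, so that only the para oxygen can later close the pyran ring.

**Step 3**
Reactants: 4 methyl 2,6-bis(methoxymethoxy)-4-[(2-methylbut-3-yn-2-yl)oxy]benzoate
Product: 7 methyl 5,7-bis(methoxymethoxy)-2,2-dimethyl-2H-chromene-6-carboxylate, via allenyl phenol 5 (not isolated), via ortho-quinone methide 6 (not isolated)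
Conditions: PhNEt2, 190 °C
Reagents that add atoms: none
Why: Aromatic propargyl Claisen rearrangement to the ortho carbon (both ortho carbons are equivalent), enolisation to 5, 1,5-hydrogen shift to 6 and oxa-6π electrocyclisation should give the 2,2-dimethyl-2H-chromene, with the ring oxygen necessarily the one para to the ester.

**Step 4**
Reactants: 7 methyl 5,7-bis(methoxymethoxy)-2,2-dimethyl-2H-chromene-6-carboxylate
Product: 8 methyl (3R,4R)-3,4-epoxy-5,7-bis(methoxymethoxy)-2,2-dimethyl-3,4-dihydro-2H-chromene-6-carboxylate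
Conditions: (R,R)-Jacobsen catalyst [(salen)MnCl, salen = N,N'-bis(3,5-di-tert-butylsalicylidene)cyclohexane-1,2-diamine dianion] (4 mol %), NaOCl (aq., pH 11.3), 4-phenylpyridine N-oxide, CH2Cl2, 0 °C
Reagents that add atoms: sodium hypochlorite, [Na+].[O-]Cl
Why: Jacobsen–Katsuki epoxidation of a cis-disubstituted conjugated olefin of the 2,2-dimethylchromene class should proceed by side-on approach to the oxo complex of trivalent manganese, the (R,R)-ligand setting C3 and C4 as R, while the ester keeps the benzylic epoxide from ionising.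

**Step 5**
Reactants: 8 methyl (3R,4R)-3,4-epoxy-5,7-bis(methoxymethoxy)-2,2-dimethyl-3,4-dihydro-2H-chromene-6-carboxylate
Product: 9 (3R)-6-(hydroxymethyl)-5,7-bis(methoxymethoxy)-2,2-dimethyl-3,4-dihydro-2H-chromen-3-ol
Conditions: LiAlH4, THF, 0 °C to 50 °C
Reagents that add atoms: none
Why: Hydride should open the epoxide at benzylic C4 (C3 is shielded by the quaternary C2), which leaves the C3–O bond and the (R) configuration untouched, and should reduce the ester to the benzylic alcohol in the same operation.

**Step 6**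
Reactants: 9 (3R)-6-(hydroxymethyl)-5,7-bis(methoxymethoxy)-2,2-dimethyl-3,4-dihydro-2H-chromen-3-ol
Product: 10 (3R)-3-hydroxy-5,7-bis(methoxymethoxy)-2,2-dimethyl-3,4-dihydro-2H-chromene-6-carbaldehyde
Conditions: MnO2, CH2Cl2, rt
Reagents that add atoms: none
Why: Chemoselective benzylic oxidation: MnO2 should oxidise only the electron-rich benzylic primary alcohol and leave the saturated secondary C3 carbinol alone.

**Step 7**
Reactants: 10 (3R)-3-hydroxy-5,7-bis(methoxymethoxy)-2,2-dimethyl-3,4-dihydro-2H-chromene-6-carbaldehyde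
Product: 11 (3R)-3,5-dihydroxy-7-(methoxymethoxy)-2,2-dimethyl-3,4-dihydro-2H-chromene-6-carbaldehyde
Conditions: HCl (cat.), MeOH, 0 °C, stopped at mono-cleavage
Reagents that add atoms: none
Why: Carbonyl-assisted selective cleavage of an ortho MOM ether: the acetal on C5 is flanked on both sides (C4a and C6) and twisted out of conjugation, so it should exchange first, after which the new phenol ties up the formyl oxygen in a hydrogen bond and the conjugated C7 acetal reacts much more slowly.

**Step 8**
Reactants: 12 4-ethynylphenol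
Product: 13 1-ethynyl-4-(methoxymethoxy)benzene
Conditions: MOMCl, i-Pr2NEt, CH2Cl2, 0 °C to rt
Reagents that add atoms: chloromethyl methyl ether (MOMCl), COCCl
Why: Standard MOM etherification masks the acidic phenol, which could otherwise bind rhodium or promote alkyne oligomerisation in the next step.

**Step 9**
Reactants: 11 (3R)-3,5-dihydroxy-7-(methoxymethoxy)-2,2-dimethyl-3,4-dihydro-2H-chromene-6-carbaldehyde; 13 1-ethynyl-4-(methoxymethoxy)benzene
Product: 14 (E)-1-[(3R)-3,5-dihydroxy-7-(methoxymethoxy)-2,2-dimethyl-3,4-dihydro-2H-chromen-6-yl]-3-[4-(methoxymethoxy)phenyl]prop-2-en-1-one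
Conditions: [RhCl(cod)]2 (2.5 mol %), dppf [Fe(C5H4PPh2)2] (5 mol %), Na2CO3 (10 mol %), toluene, 80 °C
Reagents that add atoms: none
Why: The C5 phenoxide binds monovalent rhodium, oxidative addition of the neighbouring formyl C–H gives a five-membered acyl hydride chelate of trivalent rhodium, the alkyne inserts into Rh–H in a syn fashion with rhodium on the terminal carbon, and C–C reductive elimination forms the C(=O)–CH bond. The closest known reaction type is the rhodium-catalysed, chelation-assisted intermolecular hydroacylation of alkynes with salicylaldehydes. No ring is closed and no stereocentre is formed; the E geometry follows from syn addition of H and acyl across the triple bond. The step needs linear regioselectivity, which the unhindered terminal carbon, the donor aryl group on the internal carbon and the wide-bite-angle diphosphine should secure. It also needs suppression of decarbonylation, which the O–C5–C6–C(=O)–Rh chelate provides. Closure to a flavanone should be held back because C7–O is capped as its MOM ether and the C5 phenol ends hydrogen-bonded to the new ketone, and the free C3 carbinol should be tolerated.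

**Step 10**
Reactants: 14 (E)-1-[(3R)-3,5-dihydroxy-7-(methoxymethoxy)-2,2-dimethyl-3,4-dihydro-2H-chromen-6-yl]-3-[4-(methoxymethoxy)phenyl]prop-2-en-1-one
Product: 15 (E)-3-(4-hydroxyphenyl)-1-[(3R)-3,5,7-trihydroxy-2,2-dimethyl-3,4-dihydro-2H-chromen-6-yl]prop-2-en-1-one
Conditions: HCl (1 M), MeOH, rt
Reagents that add atoms: none
Why: Acid-catalysed acetal methanolysis should free both phenols at room temperature without touching the chroman ether, the C3 carbinol or the E-enone, the reaction being stopped at full conversion to limit acid-induced closure to a flavanone.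

**Compound list**
1 | methyl 2,4,6-trihydroxybenzoate | COC(=O)c1c(O)cc(O)cc1O | starting material
2 | 3-chloro-3-methylbut-1-yne | CC(C)(Cl)C#C | starting material
3 | methyl 2,6-dihydroxy-4-[(2-methylbut-3-yn-2-yl)oxy]benzoate | COC(=O)c1c(O)cc(OC(C)(C)C#C)cc1O | intermediate
4 | methyl 2,6-bis(methoxymethoxy)-4-[(2-methylbut-3-yn-2-yl)oxy]benzoate | COC(=O)c1c(OCOC)cc(OC(C)(C)C#C)cc1OCOC | intermediate
5 | methyl 4-hydroxy-2,6-bis(methoxymethoxy)-3-(3-methylbuta-1,2-dien-1-yl)benzoate (allenyl phenol) | COC(=O)c1c(OCOC)cc(O)c(C=C=C(C)C)c1OCOC | intermediate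
6 | methyl (3Z)-2,6-bis(methoxymethoxy)-3-(3-methylbut-2-en-1-ylidene)-4-oxocyclohexa-1,5-diene-1-carboxylate (ortho-quinone methide) | COC(=O)C1=C(OCOC)/C(=C/C=C(C)C)C(=O)C=C1OCOC | intermediate
7 | methyl 5,7-bis(methoxymethoxy)-2,2-dimethyl-2H-chromene-6-carboxylate | CC1(C)C=Cc2c(O1)cc(OCOC)c(C(=O)OC)c2OCOC | intermediate
8 | methyl (3R,4R)-3,4-epoxy-5,7-bis(methoxymethoxy)-2,2-dimethyl-3,4-dihydro-2H-chromene-6-carboxylate | CC1(C)Oc2cc(OCOC)c(C(=O)OC)c(OCOC)c2[C@H]3O[C@H]31 | intermediate
9 | (3R)-6-(hydroxymethyl)-5,7-bis(methoxymethoxy)-2,2-dimethyl-3,4-dihydro-2H-chromen-3-ol | CC1(C)Oc2cc(OCOC)c(CO)c(OCOC)c2C[C@H]1O | intermediate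
10 | (3R)-3-hydroxy-5,7-bis(methoxymethoxy)-2,2-dimethyl-3,4-dihydro-2H-chromene-6-carbaldehyde | CC1(C)Oc2cc(OCOC)c(C=O)c(OCOC)c2C[C@H]1O | intermediate
11 | (3R)-3,5-dihydroxy-7-(methoxymethoxy)-2,2-dimethyl-3,4-dihydro-2H-chromene-6-carbaldehyde | CC1(C)Oc2cc(OCOC)c(C=O)c(O)c2C[C@H]1O | intermediate
12 | 4-ethynylphenol | C#Cc1ccc(O)cc1 | starting material
13 | 1-ethynyl-4-(methoxymethoxy)benzene | C#Cc1ccc(OCOC)cc1 | intermediate
14 | (E)-1-[(3R)-3,5-dihydroxy-7-(methoxymethoxy)-2,2-dimethyl-3,4-dihydro-2H-chromen-6-yl]-3-[4-(methoxymethoxy)phenyl]prop-2-en-1-one | CC1(C)Oc2cc(OCOC)c(C(=O)/C=C/c3ccc(OCOC)cc3)c(O)c2C[C@H]1O | intermediate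
15 | (E)-3-(4-hydroxyphenyl)-1-[(3R)-3,5,7-trihydroxy-2,2-dimethyl-3,4-dihydro-2H-chromen-6-yl]prop-2-en-1-one | CC1(C)Oc2cc(O)c(C(=O)/C=C/c3ccc(O)cc3)c(O)c2C[C@H]1O | target

**Totals**
Total steps: 10. Longest linear sequence: 9 (steps 1 to 7, 9 and 10).

**Steps most likely to fail**

Step 9. Hydrometalation may run in the reverse sense and deliver the acyl group to the aryl-bearing carbon, the arylacetylene may oligomerise on rhodium, or the product may close to a flavanone under the basic conditions. The fallback sets out from aldehyde 10 and alkyne 13 and returns to the route at 15. Alkyne 13 is deprotonated with n-BuLi (THF, −78 °C, excess to allow for the C3 hydroxyl) and added to 10 to give 1-[(3R)-3-hydroxy-5,7-bis(methoxymethoxy)-2,2-dimethylchroman-6-yl]-3-[4-(methoxymethoxy)phenyl]prop-2-yn-1-ol F1. Hydroxyl-directed trans-hydroalumination with NaAlH2(OCH2CH2OCH3)2 (THF, 0 °C) gives (E)-1-[(3R)-3-hydroxy-5,7-bis(methoxymethoxy)-2,2-dimethylchroman-6-yl]-3-[4-(methoxymethoxy)phenyl]prop-2-en-1-ol F2. MnO2 oxidises the allylic, benzylic carbinol to (E)-1-[(3R)-3-hydroxy-5,7-bis(methoxymethoxy)-2,2-dimethylchroman-6-yl]-3-[4-(methoxymethoxy)phenyl]prop-2-en-1-one F3, and the conditions of step 10 then remove all three MOM groups to give 15.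

Step 4. The methoxymethoxy group on C5, peri to C4, may disturb the side-on approach and lower the facial selectivity, or hypochlorite may attack the electron-rich arene. The fallback sets out from chromene 7 and returns to the route at 9. Epoxidation without chiral control (mCPBA, NaHCO3, CH2Cl2) gives racemic methyl 3,4-epoxy-5,7-bis(methoxymethoxy)-2,2-dimethylchromane-6-carboxylate F4. Benzylic hydrogenolysis (H2, Pd/C, EtOAc) gives racemic methyl 3-hydroxy-5,7-bis(methoxymethoxy)-2,2-dimethylchromane-6-carboxylate F5. Dess–Martin oxidation gives methyl 5,7-bis(methoxymethoxy)-2,2-dimethyl-3-oxochromane-6-carboxylate F6. Corey–Bakshi–Shibata reduction with the (S)-methyl oxazaborolidine and BH3·SMe2, with the quaternary C2 as the large group and the C4 methylene as the small one, should give methyl (3R)-3-hydroxy-5,7-bis(methoxymethoxy)-2,2-dimethylchromane-6-carboxylate F7. LiAlH4 then reduces the ester to give 9.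

Step 7. The acetal exchange may run on to loss of both MOM groups, or may take the C7 group instead of the C5 group. Either mono-phenol would still carry a free OH ortho to the formyl group and would converge on 15. The fallback sets out from 10 and returns to the route at 15. Both ring MOM groups are removed (HCl, MeOH, rt) to give (3R)-3,5,7-trihydroxy-2,2-dimethylchromane-6-carbaldehyde F8. Hydroacylation of 13 under the conditions of step 9 gives (E)-3-[4-(methoxymethoxy)phenyl]-1-[(3R)-3,5,7-trihydroxy-2,2-dimethylchroman-6-yl]prop-2-en-1-one F9, and the conditions of step 10 give 15.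

**Further compounds**
F1 | step 9 | 1-[(3R)-3-hydroxy-5,7-bis(methoxymethoxy)-2,2-dimethylchroman-6-yl]-3-[4-(methoxymethoxy)phenyl]prop-2-yn-1-ol | CC1(C)Oc2cc(OCOC)c(C(O)C#Cc3ccc(OCOC)cc3)c(OCOC)c2C[C@H]1O
F2 | step 9 | (E)-1-[(3R)-3-hydroxy-5,7-bis(methoxymethoxy)-2,2-dimethylchroman-6-yl]-3-[4-(methoxymethoxy)phenyl]prop-2-en-1-ol | CC1(C)Oc2cc(OCOC)c(C(O)/C=C/c3ccc(OCOC)cc3)c(OCOC)c2C[C@H]1O
F3 | step 9 | (E)-1-[(3R)-3-hydroxy-5,7-bis(methoxymethoxy)-2,2-dimethylchroman-6-yl]-3-[4-(methoxymethoxy)phenyl]prop-2-en-1-one | CC1(C)Oc2cc(OCOC)c(C(=O)/C=C/c3ccc(OCOC)cc3)c(OCOC)c2C[C@H]1O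
F4 | step 4 | racemic methyl 3,4-epoxy-5,7-bis(methoxymethoxy)-2,2-dimethylchromane-6-carboxylate | CC1(C)Oc2cc(OCOC)c(C(=O)OC)c(OCOC)c2C2OC21
F5 | step 4 | racemic methyl 3-hydroxy-5,7-bis(methoxymethoxy)-2,2-dimethylchromane-6-carboxylate | CC1(C)Oc2cc(OCOC)c(C(=O)OC)c(OCOC)c2CC1O
F6 | step 4 | methyl 5,7-bis(methoxymethoxy)-2,2-dimethyl-3-oxochromane-6-carboxylate | CC1(C)Oc2cc(OCOC)c(C(=O)OC)c(OCOC)c2CC1=O
F7 | step 4 | methyl (3R)-3-hydroxy-5,7-bis(methoxymethoxy)-2,2-dimethylchromane-6-carboxylate | CC1(C)Oc2cc(OCOC)c(C(=O)OC)c(OCOC)c2C[C@H]1O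
F8 | step 7 | (3R)-3,5,7-trihydroxy-2,2-dimethylchromane-6-carbaldehyde | CC1(C)Oc2cc(O)c(C=O)c(O)c2C[C@H]1O
F9 | step 7 | (E)-3-[4-(methoxymethoxy)phenyl]-1-[(3R)-3,5,7-trihydroxy-2,2-dimethylchroman-6-yl]prop-2-en-1-one | CC1(C)Oc2cc(O)c(C(=O)/C=C/c3ccc(OCOC)cc3)c(O)c2C[C@H]1O
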